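**Retrosynthetic overview**

1. The target is cut at the C(sp3)–C(sp2) bond of the acetoxymethyl-bearing alkene: B-alkyl Suzuki–Miyaura coupling of an oxolane-terminated pentenyl unit with an (E)-2-bromoallylic alcohol made from geraniol, followed by primary acetylation and desilylation.
2. The oxolane fragment goes back, through CBS reduction of a 3-oxolanone (carbinol centre), enzymatic resolution, anti-selective cuprate addition (methyl-bearing centre) and Baeyer–Villiger oxidation (acetyl to oxygen), to a racemic cis-3-acetyl-5-alkenyl-2,2-dimethyloxolane.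
3. Key disconnection: this 3-acyloxolane arises from a 2-alkenyl-4,4,5-trimethyl-5-vinyl-1,3-dioxolane by Prins cyclisation–pinacol rearrangement, which makes the ring CH2–CH(O) bond and the CH(acyl)–CMe2 bond in one operation. The acetal comes from a vinyl-substituted pinacol-type diol and ethyl (E)-4-oxobut-2-enoate.
4. Enabling feature: the acetal carbon C2 of the dioxolane lies between O1 (on the CMe2 carbon C4) and O3 (on the quaternary allylic carbon C5 that carries the vinyl group). The oxocarbenium ion C2=O1 is therefore held in a six-atom array with the vinyl terminus, and the C5–O3 oxygen next to the developing cation drives the 1,2-shift of C4. The acetyl carbon is a sacrificial terminator, later excised as acetate.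
5. Ring order: 1,3-dioxolane (temporary), then an oxan-4-yl cation (transient six-membered ring), then the oxolane by ring contraction; the oxolane is the only ring of the target.

Key step: step 3

Remark 1: racemic intermediates carry the prefix rac and are drawn as the enantiomer that leads to the target.
Remark 2: the bromophosphonoacetate used in step 14 is a known olefination reagent and is taken as purchasable (otherwise it is one operation, bromination and mono-debromination, from the commercial Still–Gennari phosphonate).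

**Route**

Step 1
Reactants: 1 3-hydroxy-3-methylbutan-2-one
Product: 2 rac-2,3-dimethylpent-4-ene-2,3-diol
Conditions: CH2=CHMgBr (2.4 equiv), THF, −78 °C → rt; aq NH4Cl
Reagents that add atoms: vinylmagnesium bromide C=C[Mg]Br
Why: Grignard 1,2-addition to the α-hydroxy ketone (the first equivalent forms the magnesium alkoxide, which chelates the carbonyl); the new quaternary carbinol is racemic, which is harmless because this carbon becomes the acetyl carbonyl in step 3.

Step 2
Reactants: 2 rac-2,3-dimethylpent-4-ene-2,3-diol; 3 ethyl (2E)-4-oxobut-2-enoate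
Product: 4 ethyl (2E)-3-(5-ethenyl-4,4,5-trimethyl-1,3-dioxolan-2-yl)prop-2-enoate (both acetal epimers)
Conditions: camphor-10-sulfonic acid (5 mol %), MgSO4, CH2Cl2, 0 °C → rt
Reagents that add atoms: none
Why: Acid-catalysed acetalisation of the 1,2-diol under mild conditions that should not ionise the tertiary allylic alcohol; both acetal epimers converge in step 3.

Step 3
Reactants: 4 ethyl (2E)-3-(5-ethenyl-4,4,5-trimethyl-1,3-dioxolan-2-yl)prop-2-enoate
Product: 5 rac-ethyl (2E)-3-[(2S,4S)-4-acetyl-5,5-dimethyloxolan-2-yl]prop-2-enoate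
Conditions: SnCl4 (2.2 equiv), CH2Cl2, −78 → −20 °C; then Et3N, aq NaHCO3
Reagents that add atoms: none
Why: SnCl4 opens the acetal at the C2–O3 bond (O3 is the oxygen on the quaternary allylic carbon) to give the (E)-oxocarbenium ion C2=O1 on the oxygen bound to the CMe2 carbon; the terminal vinyl carbon adds to C2 through a chair six-membered transition state (Prins step, new ring CH2–CH bond), and the incipient oxan-4-yl cation is quenched at once by 1,2-shift of the CMe2 ring carbon from the stannyloxy-bearing carbon to the cationic carbon (pinacol step, new CH–CMe2 bond), which contracts the oxane to the oxolane and turns the former carbinol carbon into the acetyl carbonyl. The closest known reaction type is the Lewis-acid-promoted Prins cyclisation–pinacol rearrangement of 4-alkenyl-1,3-dioxolanes (acetals of allylic 1,2-diols) to 3-acyltetrahydrofurans, known for vinyl-substituted tertiary carbinols and for acetals of unsaturated aldehydes (it can equally be written as a 2-oxonia-Cope rearrangement followed by aldol closure). Ring closure: the transient oxane is closed 6-endo-trig on the vinyl terminus, and the oxolane is then formed from it by ring contraction (1,2-alkyl shift), not by a direct five-membered closure. Stereocentres: C2 and C4 of the oxolane are new; the (E)-oxocarbenium ion places the propenoate arm equatorial in the chair and the suprafacial shift delivers the acetyl group to the same face, so the 2,4-cis racemate is expected (any trans isomer is removed here by chromatography because step 8 needs one relative configuration), while absolute configuration is fixed later by resolution (step 8) and the C4 centre is re-set in steps 9 and 10. The step needs C–C bond formation to outrun heterolysis of the tertiary allylic C–O bond and needs the right oxygen to carry the oxocarbenium ion: only the O1-oxocarbenium ion can reach the vinyl group in a six-membered array (the other acetal opening is reversible and unproductive), the ester-conjugated alkene is too electron-poor to compete as a nucleophile, and the oxygen on the carbon next to the developing cation supplies the driving force for the shift.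

Step 4
Reactants: 5 rac-ethyl (2E)-3-[(2S,4S)-4-acetyl-5,5-dimethyloxolan-2-yl]prop-2-enoate
Product: 6 rac-ethyl (2E)-3-[(2S,4S)-4-(acetyloxy)-5,5-dimethyloxolan-2-yl]prop-2-enoate
Conditions: mCPBA (3 equiv), NaHCO3, CH2Cl2, 0 °C → rt
Reagents that add atoms: 3-chloroperoxybenzoic acid (mCPBA) OOC(=O)c1cccc(Cl)c1
Why: Baeyer–Villiger oxidation of the methyl ketone, in which the secondary ring carbon migrates in preference to methyl with retention of configuration, while the electron-poor enoate alkene is inert to the peracid.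

Step 5
Reactants: 6 rac-ethyl (2E)-3-[(2S,4S)-4-(acetyloxy)-5,5-dimethyloxolan-2-yl]prop-2-enoate
Product: 8 rac-ethyl (3R)-3-[(2S,4S)-4-(acetyloxy)-5,5-dimethyloxolan-2-yl]butanoate, via silyl ketene acetal 7 (not isolated)
Conditions: Me2CuLi (from CuI and MeLi, 2.5 equiv), Me3SiCl (5 equiv), THF, −78 °C; aq NH4Cl/NH3
Reagents that add atoms: lithium dimethylcuprate [Li+].C[Cu-]C; chlorotrimethylsilane C[Si](C)(C)Cl (silyl group only in 7)
Why: Conjugate addition of a Gilman cuprate to an (E)-γ-alkoxy enoate, accelerated by Me3SiCl; the methyl group should add anti to the ring C–O bond (ring CH2 antiperiplanar to the incoming cuprate, ring oxygen inside), which gives the required anti relation between the new methyl-bearing centre and oxolane C2, and the acetate is untouched at −78 °C.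

Step 6
Reactants: 8 rac-ethyl (3R)-3-[(2S,4S)-4-(acetyloxy)-5,5-dimethyloxolan-2-yl]butanoate
Product: 9 rac-(3R)-3-[(2S,4S)-4-hydroxy-5,5-dimethyloxolan-2-yl]butanal
Conditions: i-Bu2AlH (3.2 equiv), CH2Cl2, −78 °C; MeOH, aq potassium sodium tartrate
Reagents that add atoms: none
Why: Low-temperature DIBAL-H reduction stops at the aluminium hemiacetal of the ethyl ester (aldehyde after work-up) and removes the acetate in the same operation; no stereocentre is touched because the methyl-bearing carbon is β to the new aldehyde.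

Step 7
Reactants: 9 rac-(3R)-3-[(2S,4S)-4-hydroxy-5,5-dimethyloxolan-2-yl]butanal
Product: 10 rac-(3S,5S)-2,2-dimethyl-5-[(2R)-pent-4-en-2-yl]oxolan-3-ol
Conditions: Ph3PCH3Br and KN(SiMe3)2 (2.5 equiv each), THF, 0 °C; then 9, −78 → 0 °C
Reagents that add atoms: methylenetriphenylphosphorane C=P(c1ccccc1)(c1ccccc1)c1ccccc1
Why: Wittig methylenation of the aldehyde, in which the free hydroxyl only consumes one equivalent of ylide and the aldehyde has no α-stereocentre that could epimerise.

Step 8
Reactants: 10 rac-(3S,5S)-2,2-dimethyl-5-[(2R)-pent-4-en-2-yl]oxolan-3-ol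
Product: 11 (3S,5S)-2,2-dimethyl-5-[(2R)-pent-4-en-2-yl]oxolan-3-ol (single enantiomer recovered unacylated)
Conditions: immobilised Candida antarctica lipase B, vinyl acetate (3 equiv), t-BuOMe, 35 °C, run slightly past half conversion; chromatography
Reagents that add atoms: none
Why: Lipase-catalysed kinetic resolution by irreversible transesterification; by the empirical size rule for secondary alcohols (large quaternary C2 flank, small CH2 flank) the (3R)-carbinol of the mirror-image (3R,5R) series should be acylated, so the wanted (3S,5S)-alcohol stays behind and is brought to high enantiomeric purity by running slightly beyond half conversion.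

Step 9
Reactants: 11 (3S,5S)-2,2-dimethyl-5-[(2R)-pent-4-en-2-yl]oxolan-3-ol
Product: 12 (5S)-2,2-dimethyl-5-[(2R)-pent-4-en-2-yl]oxolan-3-one
Conditions: Dess–Martin periodinane, NaHCO3, CH2Cl2, 0 °C → rt
Reagents that add atoms: none
Why: Dess–Martin oxidation under buffered, non-basic conditions, which avoids β-elimination of the ring oxygen (retro-oxa-Michael) that could scramble C5; the carbinol centre is erased on purpose.

Step 10
Reactants: 12 (5S)-2,2-dimethyl-5-[(2R)-pent-4-en-2-yl]oxolan-3-one
Product: 13 (3R,5S)-2,2-dimethyl-5-[(2R)-pent-4-en-2-yl]oxolan-3-ol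
Conditions: (S)-2-methyl-CBS-oxazaborolidine [(S)-tetrahydro-1-methyl-3,3-diphenyl-1H,3H-pyrrolo[1,2-c][1,3,2]oxazaborole] (0.5 equiv), catecholborane (2 equiv), toluene, −78 → −40 °C; MeOH
Reagents that add atoms: none
Why: Corey–Bakshi–Shibata reduction, in which the catalyst distinguishes the quaternary C2 flank (large) from the C4 methylene (small) and should deliver hydride to give the (3R)-carbinol trans to the C5 side chain, overriding the weak bias of the remote substituent; catecholborane leaves the terminal alkene alone and any cis-alcohol 11 formed is a separable diastereomer.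

Step 11
Reactants: 14 geraniol
Product: 15 tert-butyl{[(2E)-3,7-dimethylocta-2,6-dien-1-yl]oxy}dimethylsilane
Conditions: t-BuMe2SiCl, imidazole, CH2Cl2, rt
Reagents that add atoms: tert-butyldimethylsilyl chloride CC(C)(C)[Si](C)(C)Cl
Why: Standard silylation of the primary allylic alcohol, giving a group that survives all later steps and is removed last without touching the acetate.

Step 12
Reactants: 15 tert-butyl{[(2E)-3,7-dimethylocta-2,6-dien-1-yl]oxy}dimethylsilane
Product: 16 rac-tert-butyl{[(2E)-5-(3,3-dimethyloxiran-2-yl)-3-methylpent-2-en-1-yl]oxy}dimethylsilane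
Conditions: mCPBA (1.0 equiv), NaHCO3, CH2Cl2, −20 → 0 °C
Reagents that add atoms: 3-chloroperoxybenzoic acid (mCPBA) OOC(=O)c1cccc(Cl)c1
Why: Prilezhaev epoxidation, which should take the remote trisubstituted alkene first because the other alkene is inductively deactivated by the allylic silyloxy group; the epoxide stereocentre is destroyed in step 13.

Step 13
Reactants: 16 rac-tert-butyl{[(2E)-5-(3,3-dimethyloxiran-2-yl)-3-methylpent-2-en-1-yl]oxy}dimethylsilane
Product: 17 (4E)-6-{[tert-butyl(dimethyl)silyl]oxy}-4-methylhex-4-enal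
Conditions: H5IO6 (1.2 equiv), THF/Et2O, 0 °C
Reagents that add atoms: none
Why: Periodic acid opens the epoxide and cleaves the resulting 1,2-diol (glycol cleavage) to the aldehyde and acetone without touching the (E)-alkene.

Step 14
Reactants: 17 (4E)-6-{[tert-butyl(dimethyl)silyl]oxy}-4-methylhex-4-enal; 18 methyl 2-[bis(2,2,2-trifluoroethoxy)phosphoryl]-2-bromoacetate
Product: 19 methyl (2E,6E)-2-bromo-8-{[tert-butyl(dimethyl)silyl]oxy}-6-methylocta-2,6-dienoate
Conditions: 18, t-BuOK, 18-crown-6, THF, −78 °C; then 17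
Reagents that add atoms: none
Why: Horner–Wadsworth–Emmons olefination with a bis(trifluoroethyl) phosphonate (Still–Gennari-type kinetic control), which should place the ester cis to the alkyl chain and bromine cis to hydrogen, the (E)-α-bromoacrylate geometry needed for the stereoretentive coupling in step 16.

Step 15
Reactants: 19 methyl (2E,6E)-2-bromo-8-{[tert-butyl(dimethyl)silyl]oxy}-6-methylocta-2,6-dienoate
Product: 20 (2E,6E)-2-bromo-8-{[tert-butyl(dimethyl)silyl]oxy}-6-methylocta-2,6-dien-1-ol
Conditions: i-Bu2AlH (2.3 equiv), CH2Cl2, −78 °C; aq potassium sodium tartrate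
Reagents that add atoms: none
Why: 1,2-Reduction of the enoate to the allylic alcohol, which leaves the alkene geometry and the vinylic C–Br bond unchanged.

Step 16
Reactants: 13 (3R,5S)-2,2-dimethyl-5-[(2R)-pent-4-en-2-yl]oxolan-3-ol; 20 (2E,6E)-2-bromo-8-{[tert-butyl(dimethyl)silyl]oxy}-6-methylocta-2,6-dien-1-ol
Product: 22 (2Z,6E)-8-{[tert-butyl(dimethyl)silyl]oxy}-2-{(4R)-4-[(2S,4R)-4-hydroxy-5,5-dimethyloxolan-2-yl]pentyl}-6-methylocta-2,6-dien-1-ol, via alkylborane 21 (not isolated)
Conditions: 13, 9-BBN dimer (2.2 equiv B–H), THF, rt; then 20, PdCl2(dppf) (8 mol %; dppf = 1,1'-bis(diphenylphosphino)ferrocene), AsPh3, Cs2CO3, DMF/H2O, rt → 45 °C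
Reagents that add atoms: 9-borabicyclo[3.3.1]nonane B1C2CCCC1CCC2 (boron only in 21)
Why: Anti-Markovnikov hydroboration of the terminal alkene followed by B-alkyl Suzuki–Miyaura coupling; oxidative addition of the vinyl bromide to zerovalent palladium and reductive elimination both retain the alkene geometry, so the pentyl chain replaces bromine cis to hydrogen, and free hydroxyl groups are tolerated.

Step 17
Reactants: 22 (2Z,6E)-8-{[tert-butyl(dimethyl)silyl]oxy}-2-{(4R)-4-[(2S,4R)-4-hydroxy-5,5-dimethyloxolan-2-yl]pentyl}-6-methylocta-2,6-dien-1-ol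
Product: 23 (2Z,6E)-8-{[tert-butyl(dimethyl)silyl]oxy}-2-{(4R)-4-[(2S,4R)-4-hydroxy-5,5-dimethyloxolan-2-yl]pentyl}-6-methylocta-2,6-dien-1-yl acetate
Conditions: AcCl (1.1 equiv), 2,4,6-collidine, CH2Cl2, −78 °C
Reagents that add atoms: acetyl chloride CC(Cl)=O
Why: Chemoselective acylation of the primary allylic alcohol, since the secondary hydroxyl next to the quaternary ring carbon should react far more slowly under these conditions.

Step 18
Reactants: 23 (2Z,6E)-8-{[tert-butyl(dimethyl)silyl]oxy}-2-{(4R)-4-[(2S,4R)-4-hydroxy-5,5-dimethyloxolan-2-yl]pentyl}-6-methylocta-2,6-dien-1-yl acetate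
Product: 24 (2Z,6E)-8-hydroxy-2-{(4R)-4-[(2S,4R)-4-hydroxy-5,5-dimethyloxolan-2-yl]pentyl}-6-methylocta-2,6-dien-1-yl acetate (target)
Conditions: HF·pyridine, pyridine, THF, 0 °C → rt
Reagents that add atoms: none
Why: Fluoride cleavage of the primary silyl ether under buffered conditions that leave the allylic acetate in place, with no acyl migration expected because the free hydroxyls are remote from the ester.

**Compound list**

1 | 3-hydroxy-3-methylbutan-2-one | CC(=O)C(C)(C)O | starting material
2 | rac-2,3-dimethylpent-4-ene-2,3-diol | C=CC(C)(O)C(C)(C)O | intermediate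
3 | ethyl (2E)-4-oxobut-2-enoate | CCOC(=O)/C=C/C=O | starting material
4 | ethyl (2E)-3-(5-ethenyl-4,4,5-trimethyl-1,3-dioxolan-2-yl)prop-2-enoate (acetal epimers) | CCOC(=O)/C=C/C1OC(C)(C)C(C)(C=C)O1 | intermediate
5 | rac-ethyl (2E)-3-[(2S,4S)-4-acetyl-5,5-dimethyloxolan-2-yl]prop-2-enoate | CCOC(=O)/C=C/[C@@H]1C[C@H](C(C)=O)C(C)(C)O1 | intermediate
6 | rac-ethyl (2E)-3-[(2S,4S)-4-(acetyloxy)-5,5-dimethyloxolan-2-yl]prop-2-enoate | CCOC(=O)/C=C/[C@@H]1C[C@H](OC(C)=O)C(C)(C)O1 | intermediate
7 | rac-{[(3R)-3-[(2S,4S)-4-(acetyloxy)-5,5-dimethyloxolan-2-yl]-1-ethoxybut-1-en-1-yl]oxy}trimethylsilane (silyl ketene acetal) | CCOC(O[Si](C)(C)C)=C[C@@H](C)[C@@H]1C[C@H](OC(C)=O)C(C)(C)O1 | intermediate (not isolated)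
8 | rac-ethyl (3R)-3-[(2S,4S)-4-(acetyloxy)-5,5-dimethyloxolan-2-yl]butanoate | CCOC(=O)C[C@@H](C)[C@@H]1C[C@H](OC(C)=O)C(C)(C)O1 | intermediate
9 | rac-(3R)-3-[(2S,4S)-4-hydroxy-5,5-dimethyloxolan-2-yl]butanal | O=CC[C@@H](C)[C@@H]1C[C@H](O)C(C)(C)O1 | intermediate
10 | rac-(3S,5S)-2,2-dimethyl-5-[(2R)-pent-4-en-2-yl]oxolan-3-ol | C=CC[C@@H](C)[C@@H]1C[C@H](O)C(C)(C)O1 | intermediate
11 | (3S,5S)-2,2-dimethyl-5-[(2R)-pent-4-en-2-yl]oxolan-3-ol (single enantiomer) | C=CC[C@@H](C)[C@@H]1C[C@H](O)C(C)(C)O1 | intermediate
12 | (5S)-2,2-dimethyl-5-[(2R)-pent-4-en-2-yl]oxolan-3-one | C=CC[C@@H](C)[C@@H]1CC(=O)C(C)(C)O1 | intermediate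
13 | (3R,5S)-2,2-dimethyl-5-[(2R)-pent-4-en-2-yl]oxolan-3-ol | C=CC[C@@H](C)[C@@H]1C[C@@H](O)C(C)(C)O1 | intermediate
14 | geraniol | CC(C)=CCC/C(C)=C/CO | starting material
15 | tert-butyl{[(2E)-3,7-dimethylocta-2,6-dien-1-yl]oxy}dimethylsilane | CC(C)=CCC/C(C)=C/CO[Si](C)(C)C(C)(C)C | intermediate
16 | rac-tert-butyl{[(2E)-5-(3,3-dimethyloxiran-2-yl)-3-methylpent-2-en-1-yl]oxy}dimethylsilane | CC1(C)OC1CC/C(C)=C/CO[Si](C)(C)C(C)(C)C | intermediate
17 | (4E)-6-{[tert-butyl(dimethyl)silyl]oxy}-4-methylhex-4-enal | O=CCC/C(C)=C/CO[Si](C)(C)C(C)(C)C | intermediate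
18 | methyl 2-[bis(2,2,2-trifluoroethoxy)phosphoryl]-2-bromoacetate | COC(=O)C(Br)P(=O)(OCC(F)(F)F)OCC(F)(F)F | starting material
19 | methyl (2E,6E)-2-bromo-8-{[tert-butyl(dimethyl)silyl]oxy}-6-methylocta-2,6-dienoate | COC(=O)/C(Br)=C\CC/C(C)=C/CO[Si](C)(C)C(C)(C)C | intermediate
20 | (2E,6E)-2-bromo-8-{[tert-butyl(dimethyl)silyl]oxy}-6-methylocta-2,6-dien-1-ol | OC/C(Br)=C\CC/C(C)=C/CO[Si](C)(C)C(C)(C)C | intermediate
21 | 9-{(4R)-4-[(2S,4R)-4-hydroxy-5,5-dimethyloxolan-2-yl]pentyl}-9-borabicyclo[3.3.1]nonane | B1(CCC[C@@H](C)[C@@H]2C[C@@H](O)C(C)(C)O2)C2CCCC1CCC2 | intermediate (not isolated)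
22 | (2Z,6E)-8-{[tert-butyl(dimethyl)silyl]oxy}-2-{(4R)-4-[(2S,4R)-4-hydroxy-5,5-dimethyloxolan-2-yl]pentyl}-6-methylocta-2,6-dien-1-ol | OC/C(=C\CC/C(C)=C/CO[Si](C)(C)C(C)(C)C)CCC[C@@H](C)[C@@H]1C[C@@H](O)C(C)(C)O1 | intermediate
23 | (2Z,6E)-8-{[tert-butyl(dimethyl)silyl]oxy}-2-{(4R)-4-[(2S,4R)-4-hydroxy-5,5-dimethyloxolan-2-yl]pentyl}-6-methylocta-2,6-dien-1-yl acetate | CC(=O)OC/C(=C\CC/C(C)=C/CO[Si](C)(C)C(C)(C)C)CCC[C@@H](C)[C@@H]1C[C@@H](O)C(C)(C)O1 | intermediate
24 | (2Z,6E)-8-hydroxy-2-{(4R)-4-[(2S,4R)-4-hydroxy-5,5-dimethyloxolan-2-yl]pentyl}-6-methylocta-2,6-dien-1-yl acetate | CC(=O)OC/C(=C\CC/C(C)=C/CO)CCC[C@@H](C)[C@@H]1C[C@@H](O)C(C)(C)O1 | target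

**Step count and risks**

Total step count: 18. Longest linear sequence: 13 steps (steps 1 to 10, then 16 to 18); steps 11 to 15 make the coupling partner in parallel.

Steps most likely to fail:

1. Step 3 (key step). With the ester-conjugated oxocarbenium ion, C–C bond formation to the unactivated vinyl group may be too slow, so that heterolysis of the tertiary allylic C–O bond (elimination or shifts within the diol unit) or Lewis-acid-induced oligomerisation of the enoate consumes the acetal. Fallback: the enoate is attached after the ring is made. It sets out from 2. Acetalisation with commercial (benzyloxy)acetaldehyde (camphorsulfonic acid, MgSO4) gives 2-[(benzyloxy)methyl]-5-ethenyl-4,4,5-trimethyl-1,3-dioxolane F1. The same SnCl4-promoted rearrangement, now through a non-conjugated and more electrophilic α-alkoxy oxocarbenium ion, should give rac-1-[(3S,5S)-5-[(benzyloxy)methyl]-2,2-dimethyloxolan-3-yl]ethan-1-one F2. Baeyer–Villiger oxidation (mCPBA) gives rac-(3S,5S)-5-[(benzyloxy)methyl]-2,2-dimethyloxolan-3-yl acetate F3, hydrogenolysis (H2, Pd/C, EtOAc) gives rac-(3S,5S)-5-(hydroxymethyl)-2,2-dimethyloxolan-3-yl acetate F4, and Dess–Martin oxidation gives rac-(3S,5S)-5-formyl-2,2-dimethyloxolan-3-yl acetate F5. Wittig reaction with Ph3P=CHCO2Et then gives the (E)-enoate and the route is rejoined at 6.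

2. Step 8. The lipase may acylate the carbinol next to the quaternary ring carbon too slowly, or with too little discrimination between the enantiomers, so that the recovered alcohol is not enantiopure. Fallback: resolution by catalyst-controlled reduction instead of by acylation. It sets out from racemic 10, which is oxidised (Dess–Martin periodinane, NaHCO3) to the racemic ketone F6. Reduction with the (S)-CBS catalyst and catecholborane as in step 10 should convert the (5S) half into 13 and the (5R) half into the cis-configured (3R,5R)-2,2-dimethyl-5-[(2S)-pent-4-en-2-yl]oxolan-3-ol F7. These are diastereomers and are separated by chromatography; the route is rejoined at 13. The enantiomeric purity of 13 then rests on the facial fidelity of the catalyst.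

3. Step 5. Facial selectivity of the methyl transfer may be poor, because the only control element is the ring C–O stereocentre next to the enoate; this would give a mixture of epimers at the methyl-bearing carbon that is hard to separate. Fallback: the same 1,2-anti relationship is made by hydroboration instead of conjugate addition. It sets out from 6. Ozonolysis (O3, CH2Cl2, −78 °C; PPh3) gives the aldehyde rac-(3S,5S)-5-formyl-2,2-dimethyloxolan-3-yl acetate F5 (the same aldehyde as in the first fallback). MeMgBr (1.0 equiv, −78 °C) gives rac-(3S,5S)-5-(1-hydroxyethyl)-2,2-dimethyloxolan-3-yl acetate F8, Dess–Martin oxidation gives rac-(3S,5S)-5-acetyl-2,2-dimethyloxolan-3-yl acetate F9, and non-basic Takai–Lombardo methylenation (Zn, CH2Br2, TiCl4) gives rac-(3S,5S)-2,2-dimethyl-5-(prop-1-en-2-yl)oxolan-3-yl acetate F10. Hydroboration with 9-BBN, which for 1,1-disubstituted alkenes next to an ether stereocentre should give the 1,2-anti product, followed by Suzuki–Miyaura coupling in the same flask with bromoethene (PdCl2(dppf), K3PO4), gives rac-(3S,5S)-2,2-dimethyl-5-[(2R)-pent-4-en-2-yl]oxolan-3-yl acetate F11. Methanolysis (K2CO3, MeOH) returns to the route at 10.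

Further compounds
F1 | step 3 | 2-[(benzyloxy)methyl]-5-ethenyl-4,4,5-trimethyl-1,3-dioxolane | C=CC1(C)OC(COCc2ccccc2)OC1(C)C
F2 | step 3 | rac-1-[(3S,5S)-5-[(benzyloxy)methyl]-2,2-dimethyloxolan-3-yl]ethan-1-one | c1ccccc1COC[C@@H]2C[C@H](C(C)=O)C(C)(C)O2
F3 | step 3 | rac-(3S,5S)-5-[(benzyloxy)methyl]-2,2-dimethyloxolan-3-yl acetate | c1ccccc1COC[C@@H]2C[C@H](OC(C)=O)C(C)(C)O2
F4 | step 3 | rac-(3S,5S)-5-(hydroxymethyl)-2,2-dimethyloxolan-3-yl acetate | OC[C@@H]1C[C@H](OC(C)=O)C(C)(C)O1
F5 | step 3 | rac-(3S,5S)-5-formyl-2,2-dimethyloxolan-3-yl acetate | O=C[C@@H]1C[C@H](OC(C)=O)C(C)(C)O1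
F6 | step 8 | racemic 2,2-dimethyl-5-(pent-4-en-2-yl)oxolan-3-one (12 together with its mirror image; the mirror image is drawn) | C=CC[C@H](C)[C@H]1CC(=O)C(C)(C)O1
F7 | step 8 | (3R,5R)-2,2-dimethyl-5-[(2S)-pent-4-en-2-yl]oxolan-3-ol | C=CC[C@H](C)[C@H]1C[C@@H](O)C(C)(C)O1
F8 | step 5 | rac-(3S,5S)-5-(1-hydroxyethyl)-2,2-dimethyloxolan-3-yl acetate (carbinol epimers) | CC(O)[C@@H]1C[C@H](OC(C)=O)C(C)(C)O1
F9 | step 5 | rac-(3S,5S)-5-acetyl-2,2-dimethyloxolan-3-yl acetate | CC(=O)[C@@H]1C[C@H](OC(C)=O)C(C)(C)O1
F10 | step 5 | rac-(3S,5S)-2,2-dimethyl-5-(prop-1-en-2-yl)oxolan-3-yl acetate | C=C(C)[C@@H]1C[C@H](OC(C)=O)C(C)(C)O1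
F11 | step 5 | rac-(3S,5S)-2,2-dimethyl-5-[(2R)-pent-4-en-2-yl]oxolan-3-yl acetate | C=CC[C@@H](C)[C@@H]1C[C@H](OC(C)=O)C(C)(C)O1
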